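**Retrosynthetic overview**
- Numbering: lactone O1, C2(=O), C3, C4, C5; C7 is the carbinol carbon on C3 (ring A); C7' is the CH2 on C4 (ring B). The target is (3S,4R,7S), with the C3 and C4 substituents trans and C7–OH syn to C4 along the chain C2–C3–C7–aryl.
- Ring A and C7 are disconnected at C3–C7: enolate acylation sets C3 trans to C4, and chelate-controlled ketone reduction sets C7. This leaves a 4-arylmethyl γ-lactone with C4 as its only stereocentre.
- The feature the strategy rests on: C4 lies β to both C2 and O1, opposite the C2–O1 bond. Taking O1 out gives a 3-(arylmethyl)cyclobutanone with a mirror plane through C=O and C4. An asymmetric Baeyer–Villiger oxidation then forms C2–O1 and O1–C5 and sets C4 by choosing one of two enantiotopic CH2 groups.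
- The cyclobutanone comes from [2+2] addition of dichloroketene to silylated eugenol, then dechlorination. Eugenol supplies ring B, C7', C4 and C5; the ketene supplies C2 and C3.
- Ring order: cyclobutane (step 2), then γ-lactone by ring expansion (step 4). Stereocentre order: C4 (catalyst), C3 (trans), C7 (chelation).

Key step: step 4

Assumption: a 3-arylmethyl group is taken to follow the same sense of induction as 3-aryl groups with the phosphoric acid, so the (S)-acid is specified; if a first run gave the (S)-lactone, the mirror-image acid would be used. TBS = tert-butyldimethylsilyl.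

Step 1
Reactants: 1 eugenol (4-allyl-2-methoxyphenol)
Product: 2 tert-butyl(4-allyl-2-methoxyphenoxy)dimethylsilane
Conditions: TBSCl, imidazole, DMF, rt
Reagents that add atoms: tert-butyldimethylsilyl chloride, CC(C)(C)[Si](C)(C)Cl
Why: Silylation of the phenol (imidazole-promoted) masks the acidic, oxidisable OH for the zinc, peroxide and enolate steps and lets both phenols be freed together at the end; no stereocentre is involved.

Step 2
Reactants: 2 tert-butyl(4-allyl-2-methoxyphenoxy)dimethylsilane; 3 trichloroacetyl chloride
Product: 5 2,2-dichloro-3-{[4-(TBS-oxy)-3-methoxyphenyl]methyl}cyclobutan-1-one (racemic), via dichloroketene 4 (not isolated)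
Conditions: Zn–Cu couple, Et2O–DME, slow addition of 3, rt then gentle reflux
Reagents that add atoms: none
Why: Zinc dehalogenates 3 to dichloroketene, which undergoes thermal [2+2] cycloaddition with the terminal alkene, its carbonyl carbon bonding to the terminal CH2 and CCl2 to the internal CH (the usual regiochemistry for monosubstituted alkenes), while DME ties up ZnCl2; the new centre is racemic and stops being a stereocentre after step 3.

Step 3
Reactants: 5 2,2-dichloro-3-{[4-(TBS-oxy)-3-methoxyphenyl]methyl}cyclobutan-1-one
Product: 6 3-{[4-(TBS-oxy)-3-methoxyphenyl]methyl}cyclobutan-1-one (achiral, mirror plane through C=O and C3)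
Conditions: Zn dust, AcOH, rt
Reagents that add atoms: none
Why: Reductive dechlorination of the α,α-dichloroketone (two rounds of zinc enolate formation and protonation) should give the prochiral ketone, and the aryl silyl ether tolerates acetic acid at room temperature.

Step 4
Reactants: 6 3-{[4-(TBS-oxy)-3-methoxyphenyl]methyl}cyclobutan-1-one
Product: 8 (4R)-4-{[4-(TBS-oxy)-3-methoxyphenyl]methyl}oxolan-2-one, via Criegee hydroperoxy hemiketal 7 (not isolated)
Conditions: (S)-3,3'-di(pyren-1-yl)-5,5',6,6',7,7',8,8'-octahydro-1,1'-binaphthalene-2,2'-diyl hydrogen phosphate (10 mol %), 30% aq H2O2 (1.5 equiv), CHCl3, −40 °C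
Reagents that add atoms: hydrogen peroxide, OO
Why: Hydrogen peroxide, activated by the bifunctional phosphoric acid, adds to the strained carbonyl of 6 to give the Criegee hydroperoxy hemiketal 7, and one of the two enantiotopic ring CH2 groups then shifts from carbon to the proximal peroxide oxygen with loss of water and retention at the migrating carbon (Baeyer–Villiger oxidation). The closest known reaction is the phosphoric acid/aqueous H2O2 desymmetrisation of 3-aryl- and 3-benzylcyclobutanones to 4-substituted γ-butyrolactones. The five-membered lactone is not closed by a cyclisation but grows out of the four-membered ring through this 1,2-shift, which makes the C2–O1 and O1–C5 bonds in one event. C4 is not touched and becomes stereogenic only because the two arms are made different, so its (R) configuration is set by the chiral pocket of the catalyst, which binds the hemiketal OH and the peroxide OH on its P=O/P–OH pair and lets only one CH2 align antiperiplanar to the O–O bond. The step needs enantiotopic-group selectivity only, since the two α-carbons are constitutionally equivalent and no regioisomer can form. Chemoselectivity rests on the strain of the cyclobutanone, which reacts with H2O2 at −40 °C, while the silylated arene, insulated by one CH2, should not be oxidised.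

Step 5
Reactants: 9 vanillic acid (4-hydroxy-3-methoxybenzoic acid)
Product: 11 4-(TBS-oxy)-3-methoxybenzoic acid, via bis-silylated vanillic acid 10 (not isolated)
Conditions: TBSCl (2.5 equiv), imidazole, DMF, rt; then AcOH–THF–H2O (3:1:1), rt
Reagents that add atoms: tert-butyldimethylsilyl chloride, CC(C)(C)[Si](C)(C)Cl
Why: Exhaustive silylation followed by selective hydrolysis of the silyl ester, which is far more labile to aqueous acetic acid than the aryl silyl ether, should leave the free acid with the phenol protected.

Step 6
Reactants: 11 4-(TBS-oxy)-3-methoxybenzoic acid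
Product: 12 [4-(TBS-oxy)-3-methoxyphenyl](1H-imidazol-1-yl)methanone
Conditions: 1,1'-carbonyldiimidazole (1.1 equiv), THF, rt; CH2Cl2 solution washed quickly with cold water to remove imidazole, dried
Reagents that add atoms: 1,1'-carbonyldiimidazole, O=C(n1ccnc1)n1ccnc1
Why: Activation of the acid as its acyl imidazole (Staab method) is driven by loss of CO2 and is neutral, so the aryl silyl ether is safe; free imidazole is removed because its N–H would quench the enolate in step 7.

Step 7
Reactants: 8 (4R)-4-{[4-(TBS-oxy)-3-methoxyphenyl]methyl}oxolan-2-one; 12 [4-(TBS-oxy)-3-methoxyphenyl](1H-imidazol-1-yl)methanone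
Product: 15 (3S,4R)-3-[4-(TBS-oxy)-3-methoxybenzoyl]-4-{[4-(TBS-oxy)-3-methoxyphenyl]methyl}oxolan-2-one, via lactone lithium enolate 13 (not isolated), via keto lactone lithium enolate 14 (not isolated)
Conditions: LiN(SiMe3)2 (2.1 equiv), THF, −78 °C; then 12 in THF, −78 to −30 °C; AcOH quench at −78 °C
Reagents that add atoms: none
Why: Claisen-type C-acylation of the lactone lithium enolate by the acyl imidazole forms C3–C7, the second equivalent of base storing the product as its enolate 14 against over-addition; C3 ends trans to the C4 arylmethyl group (3S) because the acyl group enters anti to that group and the acidic 1,3-dicarbonyl centre settles to the more stable trans isomer on protonation.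

Step 8
Reactants: 15 (3S,4R)-3-[4-(TBS-oxy)-3-methoxybenzoyl]-4-{[4-(TBS-oxy)-3-methoxyphenyl]methyl}oxolan-2-one
Product: 16 (3S,4R)-3-{(S)-hydroxy[4-(TBS-oxy)-3-methoxyphenyl]methyl}-4-{[4-(TBS-oxy)-3-methoxyphenyl]methyl}oxolan-2-one
Conditions: Zn(BH4)2, Et2O–THF, −20 to 0 °C; aq NH4Cl work-up
Reagents that add atoms: none
Why: Chelation-controlled reduction of an α-substituted β-keto ester: zinc bridges the C7 ketone and C2 carbonyl oxygens, fixing C7=O syn to C2=O, and hydride adds to the face of C7 flanked by C3–H and not by C4, which gives the syn (7S) carbinol; the weakly basic reagent should neither enolise C3 nor reduce the lactone at this temperature.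

Step 9
Reactants: 16 (3S,4R)-3-{(S)-hydroxy[4-(TBS-oxy)-3-methoxyphenyl]methyl}-4-{[4-(TBS-oxy)-3-methoxyphenyl]methyl}oxolan-2-one
Product: 17 (3S,4R)-3-[(S)-hydroxy(4-hydroxy-3-methoxyphenyl)methyl]-4-[(4-hydroxy-3-methoxyphenyl)methyl]oxolan-2-one (target)
Conditions: Bu4NF (2.4 equiv), AcOH (2.4 equiv), THF, 0 °C
Reagents that add atoms: none
Why: Fluoride cleaves both aryl silyl ethers through Si–F bond formation, and the acetic acid buffer protonates the phenoxides as they form, so retro-aldol cleavage of C3–C7 and quinone methide formation at C7 should be suppressed and no stereocentre is touched.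

**Compound list**
1 | eugenol | COc1cc(CC=C)ccc1O | starting material
2 | tert-butyl(4-allyl-2-methoxyphenoxy)dimethylsilane | COc1cc(CC=C)ccc1O[Si](C)(C)C(C)(C)C | intermediate
3 | trichloroacetyl chloride | ClC(=O)C(Cl)(Cl)Cl | starting material
4 | dichloroketene | ClC(Cl)=C=O | intermediate (not isolated)
5 | 2,2-dichloro-3-{[4-(TBS-oxy)-3-methoxyphenyl]methyl}cyclobutan-1-one, racemic | COc1cc(CC2CC(=O)C2(Cl)Cl)ccc1O[Si](C)(C)C(C)(C)C | intermediate
6 | 3-{[4-(TBS-oxy)-3-methoxyphenyl]methyl}cyclobutan-1-one | COc1cc(CC2CC(=O)C2)ccc1O[Si](C)(C)C(C)(C)C | intermediate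
7 | 1-hydroperoxy-3-{[4-(TBS-oxy)-3-methoxyphenyl]methyl}cyclobutan-1-ol (Criegee adduct) | COc1cc(CC2CC(O)(OO)C2)ccc1O[Si](C)(C)C(C)(C)C | intermediate (not isolated)
8 | (4R)-4-{[4-(TBS-oxy)-3-methoxyphenyl]methyl}oxolan-2-one | COc1cc(C[C@H]2COC(=O)C2)ccc1O[Si](C)(C)C(C)(C)C | intermediate
9 | vanillic acid | COc1cc(C(=O)O)ccc1O | starting material
10 | tert-butyldimethylsilyl 4-(TBS-oxy)-3-methoxybenzoate | COc1cc(C(=O)O[Si](C)(C)C(C)(C)C)ccc1O[Si](C)(C)C(C)(C)C | intermediate (not isolated)
11 | 4-(TBS-oxy)-3-methoxybenzoic acid | COc1cc(C(=O)O)ccc1O[Si](C)(C)C(C)(C)C | intermediate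
12 | [4-(TBS-oxy)-3-methoxyphenyl](1H-imidazol-1-yl)methanone | COc1cc(C(=O)n2ccnc2)ccc1O[Si](C)(C)C(C)(C)C | intermediate
13 | lithium enolate of 8 (4R) | COc1cc(C[C@H]2COC(O[Li])=C2)ccc1O[Si](C)(C)C(C)(C)C | intermediate (not isolated)
14 | lithium enolate of 15 (4R), enolised at C3–C7 | COc1cc(C[C@H]2COC(=O)C2=C(O[Li])c2ccc(O[Si](C)(C)C(C)(C)C)c(OC)c2)ccc1O[Si](C)(C)C(C)(C)C | intermediate (not isolated)
15 | (3S,4R)-3-[4-(TBS-oxy)-3-methoxybenzoyl]-4-{[4-(TBS-oxy)-3-methoxyphenyl]methyl}oxolan-2-one | COc1cc(C[C@H]2COC(=O)[C@@H]2C(=O)c2ccc(O[Si](C)(C)C(C)(C)C)c(OC)c2)ccc1O[Si](C)(C)C(C)(C)C | intermediate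
16 | (3S,4R)-3-{(S)-hydroxy[4-(TBS-oxy)-3-methoxyphenyl]methyl}-4-{[4-(TBS-oxy)-3-methoxyphenyl]methyl}oxolan-2-one | COc1cc(C[C@H]2COC(=O)[C@@H]2[C@H](O)c2ccc(O[Si](C)(C)C(C)(C)C)c(OC)c2)ccc1O[Si](C)(C)C(C)(C)C | intermediate
17 | (3S,4R)-3-[(S)-hydroxy(4-hydroxy-3-methoxyphenyl)methyl]-4-[(4-hydroxy-3-methoxyphenyl)methyl]oxolan-2-one | COc1cc(C[C@H]2COC(=O)[C@@H]2[C@H](O)c2ccc(O)c(OC)c2)ccc1O | target

**Step count**
Total: 9 steps. Longest linear sequence: 7 steps (1, 2, 3, 4, 7, 8, 9 from eugenol); the vanillic acid branch (steps 5 and 6) is 2 steps.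

**Steps most likely to fail**

Step 4. The catalyst may discriminate poorly between the two enantiotopic migrating CH2 groups when the C3 substituent is a flexible arylmethyl group and not an aryl group, and uncatalysed background oxidation may erode the selectivity further, so 8 may be formed with insufficient enantiomeric purity. The fallback sets out from 6 and comes back at 8, and desymmetrises the ketone by deprotonation instead of migration. Ketone 6 is treated with lithium bis[(S)-1-phenylethyl]amide in THF at −100 to −78 °C with Et3SiCl present as internal quench. This chiral-base deprotonation of a 3-substituted cyclobutanone should give the (R)-configured triethylsilyl enol ether F1; the mirror-image amide is used if the sense proves opposite. Ozonolysis of the enol ether double bond (O3, CH2Cl2–MeOH, −78 °C, stopped at the first excess of ozone to spare the arene) gives the triethylsilyl ester aldehyde F2. This is reduced in the same flask with NaBH4 before the α-formyl centre can epimerise. Aqueous work-up hydrolyses the silyl ester to the (R)-hydroxy acid F3, which lactonises on mild acidification (catalytic TsOH, CH2Cl2) to 8.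

Step 8. Hydride may add with poor facial selectivity if a non-chelated rotamer of the keto lactone competes with the zinc chelate, giving the C7 epimer alongside 16. The fallback sets out from 15 and comes back at 16, and replaces substrate (chelate) control by catalyst control. Asymmetric transfer hydrogenation of the aryl ketone with RuCl(p-cymene)[(S,S)-N-tosyl-1,2-diphenylethylenediamine] in HCO2H–Et3N at rt lets the ligand dictate the C7 configuration. The (S,S) ligand is expected to give the (S)-carbinol by the aryl/alkyl rule for aryl ketones, and the acidic C3 centre stays in its favoured trans arrangement. This fallback makes no compound outside the list (none, F0).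

Step 7. The enolate may be acylated on oxygen, the silylamide may attack the acyl imidazole, or proton exchange between product and enolate may leave lactone unconverted. The fallback sets out from 8 and comes back at 15, and makes C3–C7 by aldol addition followed by oxidation. Commercial vanillin (COc1cc(C=O)ccc1O) is silylated (TBSCl, imidazole, DMF) to 4-(TBS-oxy)-3-methoxybenzaldehyde F4. The lithium enolate of 8 (LiN(SiMe3)2, THF, −78 °C) adds to it anti to the C4 substituent to give the 3,4-trans aldol as a mixture of C7 epimers F5. Oxidation with Dess–Martin periodinane (CH2Cl2, NaHCO3, rt) converges both epimers on 15.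

**Further compounds**
F1 | step 4 | (R)-tert-butyl{2-methoxy-4-[(3-(triethylsilyloxy)cyclobut-2-en-1-yl)methyl]phenoxy}dimethylsilane | COc1cc(C[C@H]2C=C(O[Si](CC)(CC)CC)C2)ccc1O[Si](C)(C)C(C)(C)C
F2 | step 4 | triethylsilyl (3R)-3-{[4-(TBS-oxy)-3-methoxyphenyl]methyl}-4-oxobutanoate | COc1cc(C[C@@H](C=O)CC(=O)O[Si](CC)(CC)CC)ccc1O[Si](C)(C)C(C)(C)C
F3 | step 4 | (3R)-4-hydroxy-3-{[4-(TBS-oxy)-3-methoxyphenyl]methyl}butanoic acid | COc1cc(C[C@@H](CO)CC(=O)O)ccc1O[Si](C)(C)C(C)(C)C
F0 | step 8 | none | none
F4 | step 7 | 4-(TBS-oxy)-3-methoxybenzaldehyde | COc1cc(C=O)ccc1O[Si](C)(C)C(C)(C)C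
F5 | step 7 | (3S,4R)-3-{hydroxy[4-(TBS-oxy)-3-methoxyphenyl]methyl}-4-{[4-(TBS-oxy)-3-methoxyphenyl]methyl}oxolan-2-one, mixture of C7 epimers | COc1cc(C[C@H]2COC(=O)[C@@H]2C(O)c2ccc(O[Si](C)(C)C(C)(C)C)c(OC)c2)ccc1O[Si](C)(C)C(C)(C)C
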